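The route is cut at C3'–C4' and C2'–CH3 of the side chain. The key step exploits the (E)-trisubstituted C2'=C3' alkene, whose C2' methyl sits next to the doubly allylic stereocentre C4' (ethyl, vinylic C5'): an alkenylmetal joined to an SN2' electrophile. In one operation, syn-methylalumination of silylated but-3-yn-1-ol and copper–carbene allylic substitution of an (E)-pent-2-enyl phosphate should set the alkene geometry and C4'. The precursor is the silyl ether alkyne, AlMe3 and the phosphate. The oxygen terminus later becomes C6 of the 1,2-dioxane ring, whose C4, C6 and C3 centres follow from one catalytic conjugate addition and two axial peroxycarbenium substitutions.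

Key step: step 3

Remarks on the chemistry:
- Ring atoms are O1, O2, C3–C6; side-chain atoms C1'–C8' are counted outward from C6.
- The side-chain centre is R both in 8 (C5) and in the target (C4'), and the C2' methyl is cis to C4' throughout, as syn-carbometalation requires.
- For each chiral catalyst the enantiomer is assumed that gives the configuration drawn.
- Compounds 17, 18 and 19 are carried as mixtures at the acetal-type carbons (C3 and/or C6), because these centres are re-formed in steps 11 and 12.

Step 1
Reactants: 1 but-3-yn-1-ol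
Product: 2 tert-butyl(but-3-ynyloxy)dimethylsilane
Conditions: TBSCl, imidazole, DMF, rt
Reagents that add atoms: tert-butyldimethylsilyl chloride, CC(C)(C)[Si](C)(C)Cl
Why: Imidazole-promoted silylation of the primary alcohol (silyl ether formation) masks the hydroxyl so that only the terminal alkyne meets AlMe3 in step 3.

Step 2
Reactants: 3 (E)-pent-2-en-1-ol; 4 diethyl chlorophosphate
Product: 5 diethyl (E)-pent-2-enyl phosphate
Conditions: Et3N, 4-(dimethylamino)pyridine (cat.), CH2Cl2, 0 °C to rt
Reagents that add atoms: none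
Why: Phosphorylation of the primary allylic alcohol (nucleophilic substitution at phosphorus) installs the leaving group for allylic substitution and leaves the (E)-alkene untouched.

Step 3
Reactants: 2 tert-butyl(but-3-ynyloxy)dimethylsilane; 6 trimethylaluminium; 5 diethyl (E)-pent-2-enyl phosphate
Product: 8 tert-butyl[(3E,5R)-5-ethyl-3-methylhepta-3,6-dienoxy]dimethylsilane, via dimethylalkenylalane 7 (not isolated)
Conditions: AlMe3 (1.5 equiv), Cp2ZrCl2 (10 mol %), CH2Cl2, 0 °C to rt; surplus AlMe3 and solvent removed in vacuo; then 5, CuCl2·2H2O (2 mol %), (4S,5S)-1-mesityl-4,5-diphenyl-3-(2-sulfonatophenyl)-4,5-dihydroimidazol-3-ium inner salt (2.5 mol %, or its antipode, chosen to give 5R), THF, −15 °C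
Reagents that add atoms: none
Why: Proposed new method: AlMe3 and catalytic Cp2ZrCl2 should add methyl and aluminium to the same face of the alkyne of 2, methyl to the internal carbon, so that alane 7 already carries the (E) geometry of C2'=C3'; transmetalation then hands the alkenyl group to monovalent copper bound to the chiral carbene, oxidative addition at the γ-carbon of phosphate 5 anti to the leaving group gives an allyl complex of trivalent copper, and C–C reductive elimination at the ethyl-bearing carbon releases 8 with the alkenyl geometry unchanged. The closest known reaction types are zirconium-catalysed methylalumination of terminal alkynes and copper–carbene-catalysed enantioselective SN2' substitution of allylic phosphates by alkenylalanes made by hydroalumination, and only their combination in one flask is untested. No ring is closed. The new stereocentre (C5 of 8, later C4', R) is set by the chiral carbene ligand on copper, which selects the face of the (E)-alkene of 5. The step needs branched (SN2') over linear attack, alkenyl over methyl transfer and retention of the (E) alkene: the diethyl phosphate leaving group on an unhindered (E)-1,2-disubstituted allyl unit favours γ-attack, the sp2 carbon should leave aluminium faster than methyl once surplus AlMe3 has been stripped before copper is added, and the terminal alkyne fixes the regiochemistry of carbometalation while the bulky silyl ether keeps the oxygen from binding aluminium.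

Step 4
Reactants: 8 tert-butyl[(3E,5R)-5-ethyl-3-methylhepta-3,6-dienoxy]dimethylsilane; 9 (Z)-hex-3-ene
Product: 10 tert-butyl[(3E,5R,6E)-5-ethyl-3-methylnona-3,6-dienoxy]dimethylsilane
Conditions: 9 (10 equiv), second-generation Hoveyda–Grubbs catalyst (5 mol %), 1,4-benzoquinone (10 mol %), CH2Cl2, 40 °C
Reagents that add atoms: none
Why: Cross-metathesis of the monosubstituted alkene of 8 with an excess of internal alkene 9 should exchange the terminal CH2 for a propylidene unit with (E) preference, because the trisubstituted alkene does not engage the ruthenium carbene and benzoquinone suppresses double-bond migration at the doubly allylic C5.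

Step 5
Reactants: 10 tert-butyl[(3E,5R,6E)-5-ethyl-3-methylnona-3,6-dienoxy]dimethylsilane
Product: 11 (3E,5R,6E)-5-ethyl-3-methylnona-3,6-dien-1-ol
Conditions: tetrabutylammonium fluoride, THF, 0 °C to rt
Reagents that add atoms: none
Why: Fluoride-induced cleavage of the silyl ether (desilylation) frees the primary alcohol and touches neither alkene nor C5.

Step 6
Reactants: 11 (3E,5R,6E)-5-ethyl-3-methylnona-3,6-dien-1-ol
Product: 12 (3E,5R,6E)-5-ethyl-3-methylnona-3,6-dienal
Conditions: Dess–Martin periodinane, NaHCO3, CH2Cl2, 0 °C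
Reagents that add atoms: none
Why: Dess–Martin oxidation under bicarbonate buffer stops at the aldehyde and stays near neutral, which should prevent migration of the β,γ-alkene into conjugation.

Step 7
Reactants: 12 (3E,5R,6E)-5-ethyl-3-methylnona-3,6-dienal
Product: 13 dimethyl [(4E,6R,7E)-6-ethyl-4-methyl-2-oxodeca-4,7-dienyl]phosphonate
Conditions: dimethyl (diazomethyl)phosphonate, SnCl2 (20 mol %), CH2Cl2, rt
Reagents that add atoms: dimethyl (diazomethyl)phosphonate, COP(=O)(C=[N+]=[N-])OC
Why: Roskamp homologation, in which SnCl2 activates the aldehyde for attack by the diazo carbon and a 1,2-hydride shift with loss of N2 gives the β-keto phosphonate without base, so the acidic doubly activated methylene and the skipped diene stay intact.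

Step 8
Reactants: 13 dimethyl [(4E,6R,7E)-6-ethyl-4-methyl-2-oxodeca-4,7-dienyl]phosphonate; 14 2,2-dimethoxyacetaldehyde
Product: 15 (2E,6E,8R,9E)-8-ethyl-1,1-dimethoxy-6-methyldodeca-2,6,9-trien-4-one
Conditions: 14 (60% in water), Ba(OH)2·8H2O, THF–H2O, 0 °C to rt
Reagents that add atoms: none
Why: Horner–Wadsworth–Emmons olefination of the stabilised phosphonate anion under mild barium hydroxide conditions should give the (E)-enone and tolerates the aqueous aldehyde and the acetal.

Step 9
Reactants: 15 (2E,6E,8R,9E)-8-ethyl-1,1-dimethoxy-6-methyldodeca-2,6,9-trien-4-one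
Product: 16 (2R,6E,8R,9E)-2,8-diethyl-1,1-dimethoxy-6-methyldodeca-6,9-dien-4-one
Conditions: Et2Zn (1.5 equiv), Cu(OTf)2 (2 mol %), (S)-1,1'-binaphthyl-2,2'-diyl N,N-bis[(R)-1-phenylethyl]phosphoramidite (4 mol %, or its antipode, chosen to give 2R), toluene, −30 °C
Reagents that add atoms: diethylzinc, CC[Zn]CC
Why: Copper-catalysed asymmetric conjugate addition, in which the phosphoramidite–copper ethyl species adds to one face of the β-carbon of the acyclic (E)-enone and so sets C2 of 16 (ring C4) as R under ligand control, while Et2Zn attacks neither the ketone nor the acetal.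

Step 10
Reactants: 16 (2R,6E,8R,9E)-2,8-diethyl-1,1-dimethoxy-6-methyldodeca-6,9-dien-4-one
Product: 18 (4R)-4-ethyl-6-[(2E,4R,5E)-4-ethyl-2-methylocta-2,5-dienyl]-3,6-dimethoxy-1,2-dioxane (C3/C6 epimer mixture), via hydroperoxy methoxy ketal 17 (not isolated)
Conditions: H2O2·urea (1.5 equiv), 10-camphorsulfonic acid (10 mol %), MeOH, 0 °C to rt
Reagents that add atoms: hydrogen peroxide (as its urea adduct), OO; methanol, CO
Why: Acid-catalysed perketalisation and transacetalisation, in which H2O2 and methanol convert the ketone into hydroperoxy ketal 17 and its hydroperoxy group then displaces one acetal methoxy group to close the six-membered peroxide, as 1,4-dicarbonyl compounds are known to do with H2O2; C4 is not enolisable and the anomeric centres are left as mixtures.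

Step 11
Reactants: 18 (4R)-4-ethyl-6-[(2E,4R,5E)-4-ethyl-2-methylocta-2,5-dienyl]-3,6-dimethoxy-1,2-dioxane
Product: 19 (4R,6R)-4,6-diethyl-6-[(2E,4R,5E)-4-ethyl-2-methylocta-2,5-dienyl]-3-methoxy-1,2-dioxane (C3 epimer mixture)
Conditions: Et2Zn (3 equiv), TMSOTf (1.1 equiv), CH2Cl2, −78 °C
Reagents that add atoms: diethylzinc, CC[Zn]CC
Why: Proposed new method: TMSOTf should ionise the ketal carbon C6 (more substituted, hence faster than the C3 acetal) to a cyclic peroxycarbenium ion, to which Et2Zn delivers ethyl along the axial trajectory of the half-chair with the C4 ethyl group pseudoequatorial, so that the new ethyl lands trans to the C4 ethyl and C6 becomes R; the closest known reaction types are Lewis acid-mediated substitution of peroxy ketals by allylsilanes and silyl enol ethers and the TMSOTf-promoted axial alkylation of cyclic acetals by dialkylzinc reagents.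

Step 12
Reactants: 19 (4R,6R)-4,6-diethyl-6-[(2E,4R,5E)-4-ethyl-2-methylocta-2,5-dienyl]-3-methoxy-1,2-dioxane
Product: 20 methyl 2-[(3R,4R,6R)-4,6-diethyl-6-[(2E,4R,5E)-4-ethyl-2-methylocta-2,5-dienyl]-1,2-dioxan-3-yl]acetate
Conditions: 1-methoxy-1-(trimethylsilyloxy)ethene (3 equiv), TMSOTf (1.1 equiv), CH2Cl2, −78 to −40 °C
Reagents that add atoms: 1-methoxy-1-(trimethylsilyloxy)ethene, C=C(OC)O[Si](C)(C)C
Why: Mukaiyama-type substitution of a cyclic peroxy acetal by a silyl ketene acetal, in which the C3 peroxycarbenium ion is attacked axially on the half-chair that keeps the C4 ethyl pseudoequatorial (a pseudoaxial C4 ethyl would clash with the axial C6 side chain), which should place the acetate arm cis to the C4 ethyl and give 3R.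

Compound list
1 | but-3-yn-1-ol | C#CCCO | starting material
2 | tert-butyl(but-3-ynyloxy)dimethylsilane | C#CCCO[Si](C)(C)C(C)(C)C | intermediate
3 | (E)-pent-2-en-1-ol | CC/C=C/CO | starting material
4 | diethyl chlorophosphate | CCOP(=O)(Cl)OCC | starting material
5 | diethyl (E)-pent-2-enyl phosphate | CC/C=C/COP(=O)(OCC)OCC | intermediate
6 | trimethylaluminium | C[Al](C)C | starting material
7 | [(1E)-4-(tert-butyldimethylsilyloxy)-2-methylbut-1-enyl]dimethylalane | C[Al](C)/C=C(\C)CCO[Si](C)(C)C(C)(C)C | intermediate
8 | tert-butyl[(3E,5R)-5-ethyl-3-methylhepta-3,6-dienoxy]dimethylsilane | C=C[C@H](/C=C(\C)CCO[Si](C)(C)C(C)(C)C)CC | intermediate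
9 | (Z)-hex-3-ene | CC/C=C\CC | starting material
10 | tert-butyl[(3E,5R,6E)-5-ethyl-3-methylnona-3,6-dienoxy]dimethylsilane | CC/C=C/[C@H](/C=C(\C)CCO[Si](C)(C)C(C)(C)C)CC | intermediate
11 | (3E,5R,6E)-5-ethyl-3-methylnona-3,6-dien-1-ol | CC/C=C/[C@H](/C=C(\C)CCO)CC | intermediate
12 | (3E,5R,6E)-5-ethyl-3-methylnona-3,6-dienal | CC/C=C/[C@H](/C=C(\C)CC=O)CC | intermediate
13 | dimethyl [(4E,6R,7E)-6-ethyl-4-methyl-2-oxodeca-4,7-dienyl]phosphonate | CC/C=C/[C@H](/C=C(\C)CC(=O)CP(=O)(OC)OC)CC | intermediate
14 | 2,2-dimethoxyacetaldehyde | COC(OC)C=O | starting material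
15 | (2E,6E,8R,9E)-8-ethyl-1,1-dimethoxy-6-methyldodeca-2,6,9-trien-4-one | CC/C=C/[C@H](/C=C(\C)CC(=O)/C=C/C(OC)OC)CC | intermediate
16 | (2R,6E,8R,9E)-2,8-diethyl-1,1-dimethoxy-6-methyldodeca-6,9-dien-4-one | CC/C=C/[C@H](/C=C(\C)CC(=O)C[C@@H](CC)C(OC)OC)CC | intermediate
17 | (2R,6E,8R,9E)-2,8-diethyl-4-hydroperoxy-1,1,4-trimethoxy-6-methyldodeca-6,9-diene (C4 epimers) | CC/C=C/[C@H](/C=C(\C)CC(OC)(OO)C[C@@H](CC)C(OC)OC)CC | intermediate
18 | (4R)-4-ethyl-6-[(2E,4R,5E)-4-ethyl-2-methylocta-2,5-dienyl]-3,6-dimethoxy-1,2-dioxane (C3/C6 epimers) | CC/C=C/[C@H](/C=C(\C)CC1(OC)C[C@@H](CC)C(OC)OO1)CC | intermediate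
19 | (4R,6R)-4,6-diethyl-6-[(2E,4R,5E)-4-ethyl-2-methylocta-2,5-dienyl]-3-methoxy-1,2-dioxane (C3 epimers) | CC/C=C/[C@H](/C=C(\C)C[C@@]1(CC)C[C@@H](CC)C(OC)OO1)CC | intermediate
20 | methyl 2-[(3R,4R,6R)-4,6-diethyl-6-[(2E,4R,5E)-4-ethyl-2-methylocta-2,5-dienyl]-1,2-dioxan-3-yl]acetate | CC/C=C/[C@H](/C=C(\C)C[C@@]1(CC)C[C@@H](CC)[C@@H](CC(=O)OC)OO1)CC | target

Total step count: 12.
Longest linear sequence: 11 steps (step 1, then steps 3 to 12); step 2 is a one-step side branch.

Steps most likely to fail

Step 3 (Proposed new method). What may go wrong: methyl instead of alkenyl transfer from aluminium, linear (SN2) attack on the phosphate, poor facial selectivity at C5, or deactivation of the copper catalyst by zirconium residues. The fallback uses known chemistry, sets out from 2 and returns at 10. Alane 7, from zirconium-catalysed methylalumination of 2, is quenched with iodine to give the vinyl iodide tert-butyl{[(3E)-4-iodo-3-methylbut-3-enyl]oxy}dimethylsilane F1. In parallel, (E)-pent-2-enal is ethylated with Et2Zn under 3-exo-morpholinoisoborneol catalysis (enantiomer giving 3R) to the allylic alcohol (3R,4E)-hept-4-en-3-ol F2. This is esterified with pyridine-2-carboxylic acid (N,N'-dicyclohexylcarbodiimide, 4-(dimethylamino)pyridine) to the picolinate (3R,4E)-hept-4-en-3-yl pyridine-2-carboxylate F3. Iodine–lithium exchange of F1 with t-BuLi followed by MgBr2·OEt2 gives the Grignard reagent [(1E)-4-(tert-butyldimethylsilyloxy)-2-methylbut-1-enyl]magnesium bromide F4. With CuBr·SMe2 this should displace the picolinate group of F3 in an anti-SN2' substitution with 1,3-chirality transfer. The conformer with the carbinol hydrogen eclipsing the alkene should give 10 directly, with the (E)-butenyl group and the 5R centre in place, so step 4 is then not needed.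

Step 11 (Proposed new method). What may go wrong: loss of a proton from the peroxycarbenium ion toward the allylic C1' (enol peroxide formation), hydride instead of ethyl transfer from zinc, attack of the organozinc at peroxide oxygen, or concurrent ionisation at C3. The fallback uses known chemistry, sets out from 18 and returns at 19. TMSOTf-mediated substitution of the C6 methoxy group by trimethyl(vinyloxy)silane, a silyl enol ether of the kind known to add to peroxy ketals, should follow the same axial course and give the aldehyde 2-[(3R,5R)-5-ethyl-3-[(2E,4R,5E)-4-ethyl-2-methylocta-2,5-dienyl]-6-methoxy-1,2-dioxan-3-yl]acetaldehyde F5. Reduction with NaBH4 in methanol at 0 °C gives the alcohol 2-[(3R,5R)-5-ethyl-3-[(2E,4R,5E)-4-ethyl-2-methylocta-2,5-dienyl]-6-methoxy-1,2-dioxan-3-yl]ethanol F6. Tosylation (TsCl, pyridine) gives the sulfonate 2-[(3R,5R)-5-ethyl-3-[(2E,4R,5E)-4-ethyl-2-methylocta-2,5-dienyl]-6-methoxy-1,2-dioxan-3-yl]ethyl 4-methylbenzenesulfonate F7. Hydride displacement with NaBH4 in DMSO should then give 19.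

Step 10. What may go wrong: over-addition of H2O2 to open-chain geminal bis-hydroperoxides, acid-induced migration of the C2'=C3' alkene into conjugation with the ketone, or cyclodehydration of the 1,4-dicarbonyl array to a furan. The fallback sets out from 16 and returns at 18. The acetal is hydrolysed under mild conditions (oxalic acid on wet silica gel) to the keto aldehyde (2R,6E,8R,9E)-2,8-diethyl-6-methyl-4-oxododeca-6,9-dienal F8. With one equivalent of ethereal H2O2 and no acid this should close to the cyclic bis-hemiperketal (4R)-4-ethyl-6-[(2E,4R,5E)-4-ethyl-2-methylocta-2,5-dienyl]-1,2-dioxane-3,6-diol F9. Methanol with trimethyl orthoformate and pyridinium p-toluenesulfonate should then convert both hydroxyl groups to methyl ethers and give 18.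

Further compounds
F1 | step 3 | tert-butyl{[(3E)-4-iodo-3-methylbut-3-enyl]oxy}dimethylsilane | I/C=C(\C)CCO[Si](C)(C)C(C)(C)C
F2 | step 3 | (3R,4E)-hept-4-en-3-ol | CC/C=C/[C@H](O)CC
F3 | step 3 | (3R,4E)-hept-4-en-3-yl pyridine-2-carboxylate | CC/C=C/[C@H](OC(=O)c1ccccn1)CC
F4 | step 3 | [(1E)-4-(tert-butyldimethylsilyloxy)-2-methylbut-1-enyl]magnesium bromide | Br[Mg]/C=C(\C)CCO[Si](C)(C)C(C)(C)C
F5 | step 11 | 2-[(3R,5R)-5-ethyl-3-[(2E,4R,5E)-4-ethyl-2-methylocta-2,5-dienyl]-6-methoxy-1,2-dioxan-3-yl]acetaldehyde | CC/C=C/[C@H](/C=C(\C)C[C@@]1(CC=O)C[C@@H](CC)C(OC)OO1)CC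
F6 | step 11 | 2-[(3R,5R)-5-ethyl-3-[(2E,4R,5E)-4-ethyl-2-methylocta-2,5-dienyl]-6-methoxy-1,2-dioxan-3-yl]ethanol | CC/C=C/[C@H](/C=C(\C)C[C@@]1(CCO)C[C@@H](CC)C(OC)OO1)CC
F7 | step 11 | 2-[(3R,5R)-5-ethyl-3-[(2E,4R,5E)-4-ethyl-2-methylocta-2,5-dienyl]-6-methoxy-1,2-dioxan-3-yl]ethyl 4-methylbenzenesulfonate | CC/C=C/[C@H](/C=C(\C)C[C@@]1(CCOS(=O)(=O)c2ccc(C)cc2)C[C@@H](CC)C(OC)OO1)CC
F8 | step 10 | (2R,6E,8R,9E)-2,8-diethyl-6-methyl-4-oxododeca-6,9-dienal | CC/C=C/[C@H](/C=C(\C)CC(=O)C[C@@H](CC)C=O)CC
F9 | step 10 | (4R)-4-ethyl-6-[(2E,4R,5E)-4-ethyl-2-methylocta-2,5-dienyl]-1,2-dioxane-3,6-diol | CC/C=C/[C@H](/C=C(\C)CC1(O)C[C@@H](CC)C(O)OO1)CC
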